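**Retrosynthetic overview**

- The strategy rests on ring A: a benzoate with the ester carbonyl on C1, OH on C2, OMe on C4 and the alkyl chain on C6 is the folded form of a 3,5,7-triketo ester, and its carboxyl is esterified by the hindered carbinol C4 of the undecyl chain that carries ring B.
- Last disconnections: three benzyl ethers (one hydrogenolysis) and the C4 methyl ether of ring A (methylation of the non-chelated phenol).
- Key disconnection: the ester C–O bond (acylketene plus alcohol 20) and the ring A C1–C6 bond (aldol, then dehydration), leading back to diketo-dioxinone 13 and alcohol 20. Ring B is bought as 5-bromoresorcinol; ring A is the only ring made and is closed last.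
- Diketo-dioxinone 13 comes from keto-dioxinone 2 (dioxinone 1 plus acetyl chloride) and Weinreb amide 12, whose C13 chain is built from (R)-1,2-epoxypentane and 8-bromooct-1-ene.
- Alcohol 20 comes from the same epoxide and 6-bromohex-1-ene, followed by a B-alkyl Suzuki coupling with dibenzylated 5-bromoresorcinol; both (R) carbinols therefore derive from one chiral-pool epoxide.

Key step: step 11

Remark 1: the carbinol of the ring A side chain is carried as a benzyl ether rather than a silyl ether, so that it survives the methanolic HCl used for aromatisation and is removed together with the two aryl benzyl ethers in one final hydrogenolysis.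
Remark 2: 6-bromohex-1-ene is added as a starting material because the ring B chain (seven CH2 between carbinol and arene) needs a C6 alkenyl nucleophile, whereas the ring A chain needs the C8 one.
Remark 3: ring A is numbered C1 (ester carbon), C2 (OH), C4 (OMe), C6 (alkyl). The open triketo ester is numbered from the ester carbonyl C1 to the ketone C7. Compounds 13 and 22 are drawn as keto tautomers.

**Route**

Step 1
Reactants: 1 2,2,6-trimethyl-4H-1,3-dioxin-4-one
Product: 2 2,2-dimethyl-6-(2-oxopropyl)-4H-1,3-dioxin-4-one
Conditions: 1 (2 equiv), LiN(SiMe3)2 (2 equiv), THF, −78 °C; then AcCl (1 equiv), −78 to −20 °C; 1 M HCl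
Reagents that add atoms: acetyl chloride, CC(=O)Cl
Why: Deprotonation of the 6-methyl group gives the extended lithium dienolate, which is C-acylated by acetyl chloride (vinylogous Claisen-type acylation), the second equivalent of enolate taking up the proton of the more acidic product.

Step 2
Reactants: 3 8-bromooct-1-ene; 4 (R)-1,2-epoxypentane
Product: 6 (R)-tridec-12-en-4-ol, via oct-7-enylmagnesium bromide 5 (not isolated)
Conditions: Mg turnings, THF, rt to 40 °C; then CuI (10 mol%), 4, THF, −30 to 0 °C; 1 M HCl
Reagents that add atoms: none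
Why: Copper-catalysed SN2 opening of the monosubstituted epoxide by the Grignard reagent occurs at the unsubstituted CH2, so the (R) carbinol is taken over unchanged from the epoxide.

Step 3
Reactants: 6 (R)-tridec-12-en-4-ol
Product: 7 (R)-10-(benzyloxy)tridec-1-ene
Conditions: NaH, BnBr, Bu4NI (cat.), THF/DMF, 0 °C to rt
Reagents that add atoms: benzyl bromide, BrCc1ccccc1
Why: Williamson etherification of the sodium alkoxide with benzyl bromide masks the only hydroxyl of this chain without touching the C–O bond of the stereocentre.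

Step 4
Reactants: 7 (R)-10-(benzyloxy)tridec-1-ene
Product: 9 (R)-10-(benzyloxy)tridecan-1-ol, via B-alkyl-9-BBN 8 (not isolated)
Conditions: 9-BBN, THF, 0 °C to rt; then NaOH (aq), H2O2, 0 °C to rt
Reagents that add atoms: hydrogen peroxide, OO
Why: Anti-Markovnikov hydroboration of the terminal alkene by 9-BBN and oxidation of the C–B bond with retention (Brown hydroboration–oxidation) should give the primary alcohol, with the benzyl ether inert.

Step 5
Reactants: 9 (R)-10-(benzyloxy)tridecan-1-ol
Product: 10 (R)-10-(benzyloxy)tridecanoic acid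
Conditions: TEMPO (cat.), PhI(OAc)2 (2.2 equiv), MeCN/H2O, rt
Reagents that add atoms: water, O
Why: Oxoammonium-mediated oxidation (TEMPO/PhI(OAc)2) takes the primary alcohol through the aldehyde hydrate to the acid under near-neutral conditions that leave the benzyl ether and the remote stereocentre alone.

Step 6
Reactants: 10 (R)-10-(benzyloxy)tridecanoic acid
Product: 12 (R)-10-(benzyloxy)-N-methoxy-N-methyltridecanamide, via acyl imidazole 11 (not isolated)
Conditions: CDI, CH2Cl2, rt; then MeNHOMe·HCl, rt
Reagents that add atoms: N,O-dimethylhydroxylamine hydrochloride, CNOC.Cl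
Why: Activation of the acid as its imidazolide followed by aminolysis is the standard Weinreb amide synthesis and involves no enolisable stereocentre.

Step 7
Reactants: 2 2,2-dimethyl-6-(2-oxopropyl)-4H-1,3-dioxin-4-one; 12 (R)-10-(benzyloxy)-N-methoxy-N-methyltridecanamide
Product: 13 6-[(13R)-13-(benzyloxy)-2,4-dioxohexadecyl]-2,2-dimethyl-4H-1,3-dioxin-4-one
Conditions: 2 (2 equiv), LiN(iPr)2 (4 equiv), THF, −78 °C; then 12 (1 equiv), −78 to −40 °C; 1 M HCl, 0 °C
Reagents that add atoms: none
Why: Double deprotonation of 2 gives a dianion that reacts at its terminal, more basic carbon with the Weinreb amide, and the chelated tetrahedral adduct collapses to the 1,3-diketone only on quench (Claisen-type C-acylation of a β-dicarbonyl dianion, Weinreb ketone synthesis).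

Step 8
Reactants: 14 5-bromoresorcinol
Product: 15 1,3-bis(benzyloxy)-5-bromobenzene
Conditions: BnBr (2.2 equiv), K2CO3, DMF, rt
Reagents that add atoms: benzyl bromide, BrCc1ccccc1
Why: Double Williamson etherification of the phenoxides protects ring B with groups that survive base, heat and palladium coupling and are removed by hydrogenolysis at the end.

Step 9
Reactants: 16 6-bromohex-1-ene; 4 (R)-1,2-epoxypentane
Product: 18 (R)-undec-10-en-4-ol, via hex-5-enylmagnesium bromide 17 (not isolated)
Conditions: Mg turnings, THF, 0 °C to rt; then CuI (10 mol%), 4, THF, −30 to 0 °C; 1 M HCl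
Reagents that add atoms: none
Why: The same copper-catalysed terminal epoxide opening as in step 2 carries the (R) centre over unchanged; the Grignard reagent is formed at or below rt to keep 5-exo cyclisation of the hexenyl radical small.

Step 10
Reactants: 18 (R)-undec-10-en-4-ol; 15 1,3-bis(benzyloxy)-5-bromobenzene
Product: 20 (4R)-11-[3,5-bis(benzyloxy)phenyl]undecan-4-ol, via B-alkyl-9-BBN 19 (not isolated)
Conditions: 9-BBN (2.5 equiv), THF, 0 °C to rt; then 15, Pd(dppf)Cl2 (5 mol%), 3 M NaOH (aq), THF, 65 °C
Reagents that add atoms: none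
Why: Terminal hydroboration followed by hydroxide-assisted transmetalation of the B-alkyl group to the arylpalladium bromide and reductive elimination forms the sp3–sp2 bond (B-alkyl Suzuki–Miyaura coupling); the excess borane covers the free hydroxyl, whose O–B bond the aqueous base cleaves again.

Step 11
Reactants: 13 6-[(13R)-13-(benzyloxy)-2,4-dioxohexadecyl]-2,2-dimethyl-4H-1,3-dioxin-4-one; 20 (4R)-11-[3,5-bis(benzyloxy)phenyl]undecan-4-ol
Product: 24 (4R)-11-[3,5-bis(benzyloxy)phenyl]undecan-4-yl 6-[(9R)-9-(benzyloxy)dodecyl]-2,4-dihydroxybenzoate, via acylketene 21 (not isolated), via triketo ester 22 (not isolated), via cyclic aldol 23 (not isolated)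
Conditions: 13 (1 equiv), 20 (1.2 equiv), PhMe (0.15 M), 110 °C; evaporate; Cs2CO3 (3 equiv), MeOH/CH2Cl2, rt; then HCl in MeOH to pH 2, rt
Reagents that add atoms: none
Why: At 110 °C the dioxinone ring of 13 loses acetone by retro-hetero-Diels–Alder reaction to give acylketene 21, whose unhindered sp carbon is attacked by the hydroxyl of 20 to give triketo ester 22, so the hindered ester C–O bond exists before ring A does and the carbinol keeps its (R) configuration because its C–O bond is never broken. Cs2CO3 then deprotonates the doubly activated C2 methylene, which adds to the C7 ketone in a 6-(enolexo)-exo-trig aldol that closes ring A through its C1–C6 bond, and methanolic HCl dehydrates aldol 23 to the arene. The closest known reaction type is the thermolysis of diketo-dioxinones in the presence of an alcohol followed by base-mediated aromatisation to resorcylate esters, a laboratory copy of polyketide folding. No lasting stereocentre is formed, since the carbinol carbon of 23 becomes an arene carbon, and both existing (R) centres lie far from every enolisable position. The step needs intermolecular ketene capture by one hydroxyl only, secured because the other carbinol and both ring B phenols are benzylated and because 20 is present in excess at moderate concentration to outrun capture by the enolised C5 oxygen (pyranone formation). It also needs aldol closure (C2 onto C7) rather than Claisen closure or lactonisation, secured by the mild carbonate base under which the most stabilised carbanion adds reversibly and the irreversible dehydration drains the equilibrium.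

Step 12
Reactants: 24 (4R)-11-[3,5-bis(benzyloxy)phenyl]undecan-4-yl 6-[(9R)-9-(benzyloxy)dodecyl]-2,4-dihydroxybenzoate
Product: 25 (4R)-11-[3,5-bis(benzyloxy)phenyl]undecan-4-yl 6-[(9R)-9-(benzyloxy)dodecyl]-2-hydroxy-4-methoxybenzoate
Conditions: MeI (1.2 equiv), K2CO3, acetone, rt
Reagents that add atoms: iodomethane, CI
Why: The C2 hydroxyl is hydrogen-bonded to the ester carbonyl and therefore less acidic and less nucleophilic, so Williamson methylation should occur at the para C4 phenol only.

Step 13
Reactants: 25 (4R)-11-[3,5-bis(benzyloxy)phenyl]undecan-4-yl 6-[(9R)-9-(benzyloxy)dodecyl]-2-hydroxy-4-methoxybenzoate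
Product: 26 5'-methoxy-integracin B, (4R)-11-(3,5-dihydroxyphenyl)undecan-4-yl 2-hydroxy-6-[(9R)-9-hydroxydodecyl]-4-methoxybenzoate
Conditions: H2 (1 atm), 10% Pd/C, EtOAc/EtOH, rt
Reagents that add atoms: none
Why: Catalytic hydrogenolysis cleaves the two aryl benzyl ethers and the secondary alkyl benzyl ether, while the non-benzylic ester C–O bond, the methyl ether and both stereocentres are left intact.

**Compound list**

1 | 2,2,6-trimethyl-4H-1,3-dioxin-4-one | CC1=CC(=O)OC(C)(C)O1 | starting material
2 | 2,2-dimethyl-6-(2-oxopropyl)-4H-1,3-dioxin-4-one | CC(=O)CC1=CC(=O)OC(C)(C)O1 | intermediate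
3 | 8-bromooct-1-ene | C=CCCCCCCBr | starting material
4 | (R)-1,2-epoxypentane, (2R)-2-propyloxirane | CCC[C@@H]1CO1 | starting material
5 | oct-7-enylmagnesium bromide (formed in the flask, step 2) | C=CCCCCCC[Mg]Br | intermediate
6 | (R)-tridec-12-en-4-ol | CCC[C@@H](O)CCCCCCCC=C | intermediate
7 | (R)-10-(benzyloxy)tridec-1-ene | CCC[C@@H](OCc1ccccc1)CCCCCCCC=C | intermediate
8 | 9-[(10R)-10-(benzyloxy)tridecyl]-9-borabicyclo[3.3.1]nonane (formed in the flask, step 4) | CCC[C@@H](OCc1ccccc1)CCCCCCCCCB1C2CCCC1CCC2 | intermediate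
9 | (R)-10-(benzyloxy)tridecan-1-ol | CCC[C@@H](OCc1ccccc1)CCCCCCCCCO | intermediate
10 | (R)-10-(benzyloxy)tridecanoic acid | CCC[C@@H](OCc1ccccc1)CCCCCCCCC(=O)O | intermediate
11 | 1-[(10R)-10-(benzyloxy)tridecanoyl]-1H-imidazole (formed in the flask, step 6) | CCC[C@@H](OCc1ccccc1)CCCCCCCCC(=O)n1ccnc1 | intermediate
12 | (R)-10-(benzyloxy)-N-methoxy-N-methyltridecanamide | CCC[C@@H](OCc1ccccc1)CCCCCCCCC(=O)N(C)OC | intermediate
13 | 6-[(13R)-13-(benzyloxy)-2,4-dioxohexadecyl]-2,2-dimethyl-4H-1,3-dioxin-4-one | CCC[C@@H](OCc1ccccc1)CCCCCCCCC(=O)CC(=O)CC1=CC(=O)OC(C)(C)O1 | intermediate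
14 | 5-bromoresorcinol | Oc1cc(O)cc(Br)c1 | starting material
15 | 1,3-bis(benzyloxy)-5-bromobenzene | Brc1cc(OCc2ccccc2)cc(OCc2ccccc2)c1 | intermediate
16 | 6-bromohex-1-ene | C=CCCCCBr | starting material
17 | hex-5-enylmagnesium bromide (formed in the flask, step 9) | C=CCCCC[Mg]Br | intermediate
18 | (R)-undec-10-en-4-ol | CCC[C@@H](O)CCCCCC=C | intermediate
19 | (4R)-11-(9-borabicyclo[3.3.1]nonan-9-yl)undecan-4-ol (formed in the flask, step 10) | CCC[C@@H](O)CCCCCCCB1C2CCCC1CCC2 | intermediate
20 | (4R)-11-[3,5-bis(benzyloxy)phenyl]undecan-4-ol | CCC[C@@H](O)CCCCCCCc1cc(OCc2ccccc2)cc(OCc2ccccc2)c1 | intermediate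
21 | (16R)-16-(benzyloxy)nonadec-1-ene-1,3,5,7-tetrone, the acylketene (formed in the flask, step 11) | CCC[C@@H](OCc1ccccc1)CCCCCCCCC(=O)CC(=O)CC(=O)C=C=O | intermediate
22 | (4R)-11-[3,5-bis(benzyloxy)phenyl]undecan-4-yl (16R)-16-(benzyloxy)-3,5,7-trioxononadecanoate (formed in the flask, step 11) | CCC[C@@H](OCc1ccccc1)CCCCCCCCC(=O)CC(=O)CC(=O)CC(=O)O[C@H](CCC)CCCCCCCc1cc(OCc2ccccc2)cc(OCc2ccccc2)c1 | intermediate
23 | (4R)-11-[3,5-bis(benzyloxy)phenyl]undecan-4-yl 6-[(9R)-9-(benzyloxy)dodecyl]-2,6-dihydroxy-4-oxocyclohex-1-ene-1-carboxylate, both epimers at the ring carbinol (formed in the flask, step 11) | CCC[C@@H](OCc1ccccc1)CCCCCCCCC1(O)CC(=O)CC(O)=C1C(=O)O[C@H](CCC)CCCCCCCc1cc(OCc2ccccc2)cc(OCc2ccccc2)c1 | intermediate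
24 | (4R)-11-[3,5-bis(benzyloxy)phenyl]undecan-4-yl 6-[(9R)-9-(benzyloxy)dodecyl]-2,4-dihydroxybenzoate | CCC[C@@H](OCc1ccccc1)CCCCCCCCc1cc(O)cc(O)c1C(=O)O[C@H](CCC)CCCCCCCc1cc(OCc2ccccc2)cc(OCc2ccccc2)c1 | intermediate
25 | (4R)-11-[3,5-bis(benzyloxy)phenyl]undecan-4-yl 6-[(9R)-9-(benzyloxy)dodecyl]-2-hydroxy-4-methoxybenzoate | CCC[C@@H](OCc1ccccc1)CCCCCCCCc1cc(OC)cc(O)c1C(=O)O[C@H](CCC)CCCCCCCc1cc(OCc2ccccc2)cc(OCc2ccccc2)c1 | intermediate
26 | 5'-methoxy-integracin B, (4R)-11-(3,5-dihydroxyphenyl)undecan-4-yl 2-hydroxy-6-[(9R)-9-hydroxydodecyl]-4-methoxybenzoate | CCC[C@@H](O)CCCCCCCCc1cc(OC)cc(O)c1C(=O)O[C@H](CCC)CCCCCCCc1cc(O)cc(O)c1 | target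

**Totals**

Total step count: 13.
Longest linear sequence: 9 steps (steps 2, 3, 4, 5, 6, 7, 11, 12, 13).

**Steps most likely to fail, with fallbacks**

Step 11. The acylketene may be captured internally by the enolised C5 oxygen, or may dimerise, faster than the hindered secondary alcohol adds. During aromatisation, Claisen-type closure or methanolysis of the new ester may also compete with the aldol. The fallback closes ring A first and makes the ester afterwards by alkoxide opening of a benzodioxinone. It sets out from 13: Et3N in CH2Cl2 at rt, without heating, should fold 13 by aldol condensation of the dioxinone C5 carbon onto the C7 ketone to 5-[(9R)-9-(benzyloxy)dodecyl]-7-hydroxy-2,2-dimethyl-4H-1,3-benzodioxin-4-one F1. MeI and K2CO3 in acetone should then give 5-[(9R)-9-(benzyloxy)dodecyl]-7-methoxy-2,2-dimethyl-4H-1,3-benzodioxin-4-one F2. The sodium alkoxide of 20 (NaN(SiMe3)2, THF, 0 °C to rt) should open the lactone of F2 with loss of acetone, freeing the C2 phenol and giving 25 directly. The route is rejoined at 25, before step 13.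

Step 7. Proton transfer from the acidic diketone product or from the α-CH2 of the amide may quench the dianion before C-acylation, and acylation at oxygen or at the internal carbon may compete. The fallback forms the same C–C bond by aldol addition to an aldehyde and then adjusts the oxidation level. It sets out from 9: Dess–Martin periodinane in CH2Cl2 should give (R)-10-(benzyloxy)tridecanal F3. Addition of F3 to the dianion of 2 (LiN(iPr)2, THF, −78 °C) should give 6-[(13R)-13-(benzyloxy)-4-hydroxy-2-oxohexadecyl]-2,2-dimethyl-4H-1,3-dioxin-4-one F4 as a mixture of carbinol epimers. A second Dess–Martin oxidation converts F4 to 13, where the route is rejoined.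

Step 10. Transmetalation of the alkylborane that carries an O-borylated hydroxyl may be slow, so that β-hydride elimination, protodeboronation and hydrodebromination of 15 take over. The fallback makes the aryl–alkyl bond by copper-catalysed Grignard alkylation and opens the epoxide last. It sets out from 15: Mg in THF should give [3,5-bis(benzyloxy)phenyl]magnesium bromide F5. Coupling of F5 with excess 1,6-dibromohexane under Li2CuCl4 catalysis (THF, 0 °C, Kochi-type coupling) should give 1,3-bis(benzyloxy)-5-(6-bromohexyl)benzene F6. Mg in THF converts F6 to {6-[3,5-bis(benzyloxy)phenyl]hexyl}magnesium bromide F7, which with CuI (cat.) and epoxide 4 at −30 to 0 °C should give 20, where the route is rejoined.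

**Further compounds**

F1 | step 11 | 5-[(9R)-9-(benzyloxy)dodecyl]-7-hydroxy-2,2-dimethyl-4H-1,3-benzodioxin-4-one | CCC[C@@H](OCc1ccccc1)CCCCCCCCc1cc(O)cc2OC(C)(C)OC(=O)c12
F2 | step 11 | 5-[(9R)-9-(benzyloxy)dodecyl]-7-methoxy-2,2-dimethyl-4H-1,3-benzodioxin-4-one | CCC[C@@H](OCc1ccccc1)CCCCCCCCc1cc(OC)cc2OC(C)(C)OC(=O)c12
F3 | step 7 | (R)-10-(benzyloxy)tridecanal | CCC[C@@H](OCc1ccccc1)CCCCCCCCC=O
F4 | step 7 | 6-[(13R)-13-(benzyloxy)-4-hydroxy-2-oxohexadecyl]-2,2-dimethyl-4H-1,3-dioxin-4-one, both carbinol epimers | CCC[C@@H](OCc1ccccc1)CCCCCCCCC(O)CC(=O)CC1=CC(=O)OC(C)(C)O1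
F5 | step 10 | [3,5-bis(benzyloxy)phenyl]magnesium bromide | Br[Mg]c1cc(OCc2ccccc2)cc(OCc2ccccc2)c1
F6 | step 10 | 1,3-bis(benzyloxy)-5-(6-bromohexyl)benzene | BrCCCCCCc1cc(OCc2ccccc2)cc(OCc2ccccc2)c1
F7 | step 10 | {6-[3,5-bis(benzyloxy)phenyl]hexyl}magnesium bromide | Br[Mg]CCCCCCc1cc(OCc2ccccc2)cc(OCc2ccccc2)c1
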